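Numbering used throughout, also for monocyclic ring A intermediates: C1 and C5 are the bridgeheads, C9 the bridging ketone, ring A = C1–C2–C3–C4–C5–C9, ring B = C1–C9–C5–C6–C7–C8, and G1–G8 are the geranyl carbons counted from C7. Compounds are numbered 1–29 in order of first appearance in the steps; 29 is the target.

## Analysis of the target

CNP0285073.1 (29) is a type B polyprenylated acylphloroglucinol: a bicyclo[3.3.1]nonane-2,4,9-trione whose ring A carries the 3-hydroxybenzoyl group on C3 as an enolised β-triketone, and whose ring B is a chair bridged at C9. Both bridgeheads carry prenyl, C8 is quaternary with methyl and homoprenyl, and C7 carries geranyl. There are four stereocentres, 1S,5S,7R,8S for the tautomer drawn: C1 and C5 are tied to each other by the bridge, C8 has methyl axial and homoprenyl equatorial on ring B, and the C7 geranyl is equatorial, trans to homoprenyl and cis to methyl. The sensitive groups are five trisubstituted alkenes (no acid, electrophilic halogen, ozone or hydrogenation), the non-enolisable 1,3-diketone units across C1 and C5 (retro-Claisen with hard nucleophiles), and the phenol. The difficulty lies in three quaternary carbons, two of them (C1 and C8) adjacent, and in a phloroglucinol-type ring A that tends to rearomatise and to direct every allyl group or electrophile to C3. The strategy rests on C6: it is a bare methylene between quaternary C5 and the C7 methine, and the geranyl alkene G2=G3 is allylic to C7. A C6 radical adding to C7 of a C7=G1–G2=G3 diene therefore closes ring B, and hydrogen transfer to G1 leaves the geranyl group.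

## Retrosynthetic reasoning

**29 ⇒ 28 ⇒ 25 + 26.** The last bonds cut are the two O–methyl bonds of 28 and, before them, the C3–acyl bond. In 25, C3–H is the only acidic hydrogen because C1 and C5 are quaternary, so metalation at C3 and acylation with 26 is unambiguous. Leaving the aroyl group to the end keeps a chelating triketone and a phenol out of the radical step. The ether cleavage has to avoid acid, which would cyclise prenyl groups onto the enol.

**25 ⇒ 24 (C6–C7).** Cutting C6–C7 removes ring B and the C7 stereocentre at once, while C1, C5 and C8 stay quaternary in the precursor. C6 is neopentyl-like and is useless as a nucleophile or SN2 electrophile, so a radical is its only practical reactive form. The forward closure must beat the 1,2-acyl shift of a β-keto radical. For that reason C4 must be the carbonyl of a vinylogous ester and not an enol ether carbon: a C4=C3 alkene next to the radical would undergo the much faster 1,2-vinyl shift. The methyl enol ether of 24 therefore sits on O2.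

**24 ⇒ 22 ⇒ 21 ⇒ 20 ⇒ 19.** The C6 iodide is traced to acid 22 by decarboxylative iodination. A carboxymethyl group is the C6 precursor that survives enolate chemistry at C5; a halomethyl or alkoxymethyl group there would be expelled. Enol ether 21 comes from diketone 20, and 20 from the C3 dimethyl ketal 19. The methylation of 20 has to put the methyl group on O2, the oxygen on the more hindered C1 side, so its regioselectivity is a point of risk that is taken up at the end. C3 is carried as a ketal up to 19 for two reasons. First, C3–H is where allyl groups, electrophiles and Cope shifts otherwise end up. Second, a C3 methylene would make the two arms leaving C1 (via C2 and via C9) interconvertible by enolisation once C5 is also a methylene, and that would erase the C1 configuration.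

**19 ⇒ 17 + 18; 17 ⇒ 15 + 16.** At C5 the prenyl bond is cut first and the C5–C6 bond second. An electrophile adds to the C5 enolate on the face opposite the tertiary C8 substituent on C1, and ring B can only close if C6 is cis to C8. So C6 must be in place first and prenyl must come last. With C3 blocked, C5 is the only acidic carbon of 15.

**15 ⇒ 14 ⇒ 13 + 4.** The diene is cut between G1 and G2 (Heck). Carrying the whole dienyl chain through the sigmatropic step would need an ether of a bis-allylic carbinol, in which two allyl arms of unlike geometry compete. The vinyl group of 13 and iodide 4 avoid this, and because C8 is quaternary, β-hydride elimination has only one direction.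

**13 ⇒ 12 ⇒ 11 ⇒ 9 + 10.** The bond between the two quaternary carbons C1 and C8 is cut as a [3,3] shift from O9. With the ether on O9, a chair transition state needs the Z alkene of 10 to place methyl and homoprenyl on C8 as in the target; an E alkene would lead to the opposite configuration at C8. The shift is run on the non-aromatic dienone 11, because on an aromatic ring A the allyl group would end on the unsubstituted C3 position, directly or by a following Cope shift. After the shift, C1 of 12 lies between two carbonyl groups, so no Cope shift can follow. The rearrangement gives racemic 12, which is resolved to 13.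

**9 ⇒ 6 + 7; 6 ⇒ 5.** Ring A comes from phenol 5 by oxidative dearomatisation. Quinone monoketal 6 is symmetrical, so hydrolysis of either enol ether gives the same dione enolate 8, whose central carbon is C1 and is alkylated by 7. The ketal then makes O2 the hindered and O9 the accessible oxygen of 9.

**4 ⇒ 2 ⇒ 1.** The E trisubstituted iodide is cut at the methyl–carbon and C–I bonds of a carbometalation of alkyne 2, itself from bromide 1.

## Alternatives that were turned down

**Alternative 1:** The C8–homoprenyl and C1–prenyl bonds are cut on a preformed ring B enone carrying the C1 acetyl group. Forward, a copper-catalysed 1,4-addition of a homoprenyl nucleophile to C8 is followed by trapping of the enolate at C1 with prenyl bromide 7, giving A1; ring A would then close by Claisen condensation of the acetyl group onto the C5 ester.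
- For: the two adjacent quaternary carbons arise in one flask, and all four stereocentres sit on one chair, so the C7 geranyl group can steer the cuprate.
- Against: the acceptor carbon is fully substituted and flanked by the C7 side chain. The intermediate is a fully substituted diketone enolate that is likely to be prenylated on oxygen. The enone precursor of A1 (C5 quaternary ester, C7 stereocentre) needs a long synthesis of its own. The final condensation has to attack an ester on a quaternary carbon while the 1,3-diketone at C1 is open to retro-Claisen cleavage.
- Comparison: this route is stronger in fixing all stereocentres by substrate control on one ring, possibly without resolution. The chosen route offers ring A in one step from a commercial phenol and a C1–C8 bond made by an intramolecular sigmatropic shift instead of two intermolecular attacks at neopentyl positions.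

**Alternative 2:** The C1–C2 bond is cut. Forward, a cationic monovalent gold catalyst activates a terminal alkyne, and C1 of a C9 silyl enol ether attacks C2 in a 6-endo-dig closure that forms ring A and gives A2.
- For: carbocyclisations of this type are the best-precedented way to forge a bridgehead quaternary carbon of this core, and the conditions are neutral.
- Against: the substrate needs a tetrasubstituted C9=C1 silyl enol ether next to quaternary C8, and an alkynyl carbinol chain on quaternary C5. The alkenophilic catalyst meets five alkenes, one of them in an enyne relationship with the alkyne. A2 lacks the C2 oxygen, so ring A must still be oxidised at C2 and C4 in the presence of all those alkenes, several redox steps after the key step.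
- Comparison: the key step of this alternative has closer precedent than a radical closure that competes with an acyl shift, and it is stronger there. The chosen route delivers ring A at the trione oxidation level from the start, so that only protecting-group and acylation steps follow ring closure.

**Alternative 3:** The C4–C5 bond is cut. Forward, the potassium enolate at C5 of a ring B ketone adds to the aldehyde of an E β-methoxy enal on C1, closing ring A to carbinol A3; one oxidation would give 25.
- For: it converges on the same bicyclic vinylogous ester 25, makes the C5 quaternary bridgehead and ring A together, and avoids tin and radical rearrangements.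
- Against: an aldol that forms a strained β-hydroxy ketone with a quaternary α-carbon is reversible and tends to revert. The enolate must be formed beside a base-sensitive β-methoxy enal. The precursor of A3 needs ring B with three contiguous stereocentres and an acyl-type substituent on quaternary C1.
- Comparison: it is equal or better in steps after ring closure. The chosen route offers an irreversible bond formation and a much shorter way to the cyclisation substrate.

Key step: step 15

Remarks on the chemistry:
- Enolisable 1,3-diones (9, 15, 17, 20) are drawn as one tautomer; 17 is a mixture of C5 epimers that converge in step 10.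
- The two enantiomers of 12 are assigned by vibrational circular dichroism or by anomalous-dispersion X-ray analysis of a crystalline derivative, and the one drawn as 13 is carried on.
- 2-(Trimethylsilyl)ethyl bromoacetate 16 and prenyl acetate 18 are taken as purchased.

## Route

Step 1
Reactants: 1 5-bromo-2-methylpent-2-ene
Product: 2 6-methylhept-5-en-1-yne
Conditions: LiC≡CH·H2NCH2CH2NH2, DMSO, 10 °C → rt
Reagents that add atoms: lithium acetylide (ethylenediamine complex), [Li]C#C
Why: SN2 alkylation of an acetylide by a primary homoallylic bromide; the ethylenediamine complex in DMSO keeps elimination low.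

Step 2
Reactants: 2 6-methylhept-5-en-1-yne
Product: 4 (E)-1-iodo-2,6-dimethylhepta-1,5-diene, via alkenylalane 3 (not isolated)
Conditions: AlMe3 (2 equiv), Cp2ZrCl2 (20 mol %), CH2Cl2, 0 °C → rt; then I2, THF, −30 → 0 °C
Reagents that add atoms: trimethylaluminium, C[Al](C)C; iodine, II
Why: Negishi carboalumination adds methyl and aluminium syn across the terminal alkyne with methyl on the internal carbon; iodinolysis of the C–Al bond goes with retention and should give the E iodide.

Step 3
Reactants: 5 3,4,5-trimethoxyphenol
Product: 6 3,4,4,5-tetramethoxycyclohexa-2,5-dien-1-one (C9 ketone; C2 and C4 methyl enol ethers; C3 dimethyl ketal)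
Conditions: PhI(OAc)2, MeOH, 0 °C
Reagents that add atoms: methanol, CO
Why: Oxidative dearomatisation of a para-methoxyphenol to the para-quinone monoketal; the ketal carbon is the future C3 and keeps ring A from rearomatising.

Step 4
Reactants: 6 3,4,4,5-tetramethoxycyclohexa-2,5-dien-1-one; 7 prenyl bromide
Product: 9 3-hydroxy-4,4,5-trimethoxy-2-(3-methylbut-2-enyl)cyclohexa-2,5-dien-1-one (C1 prenyl; C2/C9 dione as enol; C3 ketal; C4 methyl enol ether), via sodium enolate 8 (not isolated)
Conditions: 1 M NaOH, THF, 40 °C; then prenyl bromide, rt; NaH2PO4 work-up (pH 5)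
Reagents that add atoms: sodium hydroxide, [Na+].[OH-]
Why: Hydroxide adds to one of the two equivalent β-methoxy enone carbons and expels methoxide (vinylogous ester hydrolysis; the enolate formed resists a second hydrolysis). The cyclic 1,3-dione anion is then C-alkylated at its central carbon C1 by the allylic bromide in water.

Step 5
Reactants: 9 C1-prenyl dione; 10 nerol
Product: 12 racemic 2-(3,7-dimethylocta-1,6-dien-3-yl)-4,4,5-trimethoxy-2-(3-methylbut-2-enyl)cyclohex-5-ene-1,3-dione (C1 and C8 relative configuration as in the target), via neryl enol ether 11 (not isolated)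
Conditions: PPh3, DIAD, toluene, 0 °C → rt; then 110 °C
Reagents that add atoms: none
Why: Mitsunobu O-alkylation of the acidic dione at the less hindered oxygen O9 (O2 is flanked by the ketal) gives the allyl vinyl ether. Claisen rearrangement from O9 to C1 through a chair with the Z neryl terminus should place methyl and homoprenyl on C8 so that C1 and C8 have the relative configuration of the target. C1 then lies between two carbonyl groups and cannot undergo a Cope shift.

Step 6
Reactants: 12 racemic Claisen product
Product: 13 enantiomer of 12 with C1 and C8 configured as in the target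
Conditions: preparative SFC on amylose tris(3,5-dimethylphenylcarbamate), CO2/i-PrOH, 35 °C
Reagents that add atoms: none
Why: Resolution by chromatography on a chiral stationary phase; C1 and C8 are the only stereocentres at this point, and C5 and C7 are later set relative to them.

Step 7
Reactants: 13 resolved vinyl compound; 4 (E)-1-iodo-2,6-dimethylhepta-1,5-diene
Product: 14 4,4,5-trimethoxy-2-(3-methylbut-2-enyl)-2-[(7E,9E)-2,6,10,14-tetramethylpentadeca-2,7,9,13-tetraen-6-yl]cyclohex-5-ene-1,3-dione (E,E C7=G1–G2=G3 diene on C8)
Conditions: Pd(OAc)2 (10 mol %), Bu4NCl, NaHCO3, DMF, 60 °C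
Reagents that add atoms: none
Why: Mizoroki–Heck reaction: the alkenylpalladium species inserts into the terminal vinyl group, and because C8 is quaternary, β-hydride elimination can only occur toward G1, which should give the E,E diene; trisubstituted alkenes do not compete.

Step 8
Reactants: 14 dienyl enol ether
Product: 15 2,2-dimethoxy-4-(3-methylbut-2-enyl)-4-[(7E,9E)-2,6,10,14-tetramethylpentadeca-2,7,9,13-tetraen-6-yl]cyclohexane-1,3,5-trione (C2, C4, C9 ketones; C3 ketal; C5 methylene)
Conditions: 1 M HCl, THF, 0 °C → rt
Reagents that add atoms: water, O
Why: Acid hydrolysis of the methyl vinylogous ester (water adds at C4). The C3 ketal, flanked by carbonyl groups, ionises far more slowly and should survive. C5 becomes the central carbon of a 1,3-dione.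

Step 9
Reactants: 15 trione ketal; 16 2-(trimethylsilyl)ethyl bromoacetate
Product: 17 C5-[2-oxo-2-(2-trimethylsilylethoxy)ethyl] derivative of 15 (C5 epimers)
Conditions: K2CO3, acetone, rt → 40 °C
Reagents that add atoms: none
Why: C-alkylation of a cyclic 1,3-dione with an α-bromo ester; C5 is the only acidic carbon because C3 is a ketal. The new centre is epimerisable and is fixed in step 10.

Step 10
Reactants: 17 C5 acetate ester; 18 prenyl acetate
Product: 19 C5-prenylated ketal ester (C5: prenyl trans and CH2CO2R cis to C8; C1, C5, C8 as in the target)
Conditions: NaH, THF, 0 °C; then Pd(PPh3)4 (5 mol %), prenyl acetate, rt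
Reagents that add atoms: none
Why: Tsuji–Trost allylation: the sodium enolate attacks the π-prenyl complex of palladium at its unsubstituted terminus (linear prenyl, C- rather than O-alkylation). It attacks on the ring face opposite the tertiary C8 substituent on C1, so that the acetate arm (future C6) ends cis to C8.

Step 11
Reactants: 19 C5-prenylated ketal ester
Product: 20 trione ester with C3 methylene (C2, C4, C9 ketones)
Conditions: SmI2 (5 equiv), THF/MeOH, −78 → −30 °C
Reagents that add atoms: none
Why: SmI2 reduction of an α,α-dimethoxy ketone: electron transfer to the chelated C2 or C4 carbonyl expels methoxide, the samarium enolate is protonated by methanol, and repetition gives the C3 methylene. Esters, isolated alkenes and the diene are not reduced.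

Step 12
Reactants: 20 trione ester
Product: 21 C2 methyl enol ether ester (C2–OMe, C2=C3, C4 ketone)
Conditions: Me3SiCHN2, toluene/MeOH, 0 °C; chromatographic separation
Reagents that add atoms: (trimethylsilyl)diazomethane, C[Si](C)(C)C=[N+]=[N-]
Why: O-Methylation of the enolised 1,3-dione by diazomethane formed in situ gives the methyl vinylogous ester. The ambident enolate can also be methylated on O4, so 21 has to be separated from its regioisomer, and the handling of that isomer is set out under the least certain steps. Only 21 has C4 as a carbonyl next to the future radical.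

Step 13
Reactants: 21 C2 methyl enol ether ester
Product: 22 C5-acetic acid (C2 methyl enol ether)
Conditions: Bu4NF, THF, 0 °C → rt; aq. NH4Cl
Reagents that add atoms: none
Why: Fluoride attacks silicon and the ester fragments to carboxylate, ethene and Me3SiF; the enol ether and the diketones are not touched.

Step 14
Reactants: 22 C5-acetic acid
Product: 24 C5 iodomethyl compound (precursor of the key step), via thiohydroxamate ester 23 (not isolated)
Conditions: N-hydroxypyridine-2-thione, DCC, DMAP (cat.), CH2Cl2, 0 °C, dark; then CHI3 (excess), hν (tungsten lamp), 15 °C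
Reagents that add atoms: iodoform, IC(I)I
Why: Barton decarboxylative iodination: the O-acyl thiohydroxamate fragments under visible light to the C6 radical, which should take iodine from the excess iodoform before it can cyclise.

Step 15
Reactants: 24 C5 iodomethyl compound
Product: 25 bicyclic methyl vinylogous ester (2-methoxybicyclo[3.3.1]non-2-ene-4,9-dione with C1 and C5 prenyl, C7 geranyl, C8 methyl and homoprenyl)
Conditions: Bu3SnH (1.3 equiv, syringe pump), Et3B (0.3 equiv), air, toluene (0.01 M), rt
Reagents that add atoms: none
Why: Et3B and oxygen start the chain at room temperature and the tributyltin radical abstracts iodine from the neopentyl C6–I bond. The primary C6 radical adds to C7, the terminus of the E,E diene, in a 6-exo-trig closure that forms C6–C7 and ring B of the bicyclo[3.3.1]nonane. The closest known reaction type is the tin hydride-mediated 6-exo cyclisation of alkyl radicals onto 1,3-dienes. The allyl radical takes hydrogen from Bu3SnH at its less substituted end G1, which should leave the trisubstituted E G2=G3 alkene of geranyl. C7 is set in a chair-like transition state with the diene remainder equatorial, away from C2–C4 of ring A, so the geranyl group ends trans to the C8 homoprenyl; C1, C5 and C8 are already fixed. The step needs cyclisation to outrun the 1,2-acyl shift of the β-keto radical and direct reduction: the conjugated diene is a fast acceptor, C4 is a deactivated vinylogous ester carbonyl, and the stannane is added slowly at high dilution. The only other 6-exo acceptor, the C1 prenyl group, is trans to C6 on ring A and cannot be reached. Room-temperature initiation is chosen because 24 contains the 1,5-diene G1=C7–C8–C1–C2=C3 and a weak C1–C8 bond, which could undergo Cope shift or homolysis on heating.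

Step 16
Reactants: 25 bicyclic methyl vinylogous ester; 26 3-methoxybenzoyl chloride
Product: 28 C3-(3-methoxybenzoyl) bicyclic methyl vinylogous ester, via C3 lithio compound 27 (not isolated)
Conditions: lithium 2,2,6,6-tetramethylpiperidide, THF, −78 °C; then 3-methoxybenzoyl chloride, −78 → −40 °C
Reagents that add atoms: none
Why: C3–H is the only acidic hydrogen because the positions flanking the vinylogous ester are quaternary bridgeheads; the vinyllithium is acylated by the acid chloride, a known C3 acylation of bridged vinylogous esters.

Step 17
Reactants: 28 C3-(3-methoxybenzoyl) bicyclic methyl vinylogous ester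
Product: 29 CNP0285073.1, (1S,5S,7R,8S)-4-hydroxy-3-(3-hydroxybenzoyl)-8-methyl-1,5-bis(3-methylbut-2-enyl)-7-[(2E)-3,7-dimethylocta-2,6-dienyl]-8-(4-methylpent-3-enyl)bicyclo[3.3.1]non-3-ene-2,9-dione
Conditions: NaSEt, DMF, 120 °C; then 1 M HCl (work-up)
Reagents that add atoms: none
Why: Thiolate SN2 demethylation should cleave both the vinylogous methyl ester and the aryl methyl ether; the product is held as its trione enolate and phenolate until acidification, and no acid strong enough to cyclise prenyl groups onto the enol is used.

## Compound list

1 | 5-bromo-2-methylpent-2-ene | CC(C)=CCCBr | starting material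
2 | 6-methylhept-5-en-1-yne | CC(C)=CCCC#C | intermediate
3 | (E)-(2,6-dimethylhepta-1,5-dienyl)dimethylalane | CC(C)=CCC/C(C)=C/[Al](C)C | intermediate
4 | (E)-1-iodo-2,6-dimethylhepta-1,5-diene | CC(C)=CCC/C(C)=C/I | intermediate
5 | 3,4,5-trimethoxyphenol | COc1cc(O)cc(OC)c1OC | starting material
6 | 3,4,4,5-tetramethoxycyclohexa-2,5-dien-1-one | COC1=CC(=O)C=C(OC)C1(OC)OC | intermediate
7 | prenyl bromide (1-bromo-3-methylbut-2-ene) | CC(C)=CCBr | starting material
8 | sodium enolate of 3-hydroxy-4,4,5-trimethoxycyclohexa-2,5-dien-1-one | [Na+].COC1=CC(=O)C=C([O-])C1(OC)OC | intermediate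
9 | 3-hydroxy-4,4,5-trimethoxy-2-(3-methylbut-2-enyl)cyclohexa-2,5-dien-1-one | COC1=CC(=O)C(CC=C(C)C)=C(O)C1(OC)OC | intermediate
10 | nerol, (2Z)-3,7-dimethylocta-2,6-dien-1-ol | CC(C)=CCC/C(C)=C\CO | starting material
11 | 3-[(2Z)-3,7-dimethylocta-2,6-dienyloxy]-5,6,6-trimethoxy-2-(3-methylbut-2-enyl)cyclohexa-2,4-dien-1-one (O9 neryl enol ether) | COC1=CC(OC/C=C(C)\CCC=C(C)C)=C(CC=C(C)C)C(=O)C1(OC)OC | intermediate
12 | racemic 2-(3,7-dimethylocta-1,6-dien-3-yl)-4,4,5-trimethoxy-2-(3-methylbut-2-enyl)cyclohex-5-ene-1,3-dione (racemate; SMILES drawn for the enantiomer carried on) | C=C[C@](C)(CCC=C(C)C)[C@]1(CC=C(C)C)C(=O)C(OC)(OC)C(OC)=CC1=O | intermediate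
13 | single enantiomer of 12 with C1 and C8 as in the target | C=C[C@](C)(CCC=C(C)C)[C@]1(CC=C(C)C)C(=O)C(OC)(OC)C(OC)=CC1=O | intermediate
14 | 4,4,5-trimethoxy-2-(3-methylbut-2-enyl)-2-[(7E,9E)-2,6,10,14-tetramethylpentadeca-2,7,9,13-tetraen-6-yl]cyclohex-5-ene-1,3-dione | CC(C)=CCC/C(C)=C/C=C/[C@](C)(CCC=C(C)C)[C@]1(CC=C(C)C)C(=O)C(OC)(OC)C(OC)=CC1=O | intermediate
15 | 2,2-dimethoxy-4-(3-methylbut-2-enyl)-4-[(7E,9E)-2,6,10,14-tetramethylpentadeca-2,7,9,13-tetraen-6-yl]cyclohexane-1,3,5-trione | CC(C)=CCC/C(C)=C/C=C/[C@](C)(CCC=C(C)C)[C@]1(CC=C(C)C)C(=O)C(OC)(OC)C(=O)CC1=O | intermediate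
16 | 2-(trimethylsilyl)ethyl bromoacetate | C[Si](C)(C)CCOC(=O)CBr | starting material
17 | 2-(trimethylsilyl)ethyl ester of the C5-acetic acid of 15 (C5 epimers) | CC(C)=CCC/C(C)=C/C=C/[C@](C)(CCC=C(C)C)[C@]1(CC=C(C)C)C(=O)C(OC)(OC)C(=O)C(CC(=O)OCC[Si](C)(C)C)C1=O | intermediate
18 | prenyl acetate (3-methylbut-2-enyl acetate) | CC(=O)OCC=C(C)C | starting material
19 | C5-prenylated ketal ester (C5 quaternary: prenyl and CH2CO2CH2CH2SiMe3; C2, C4, C9 ketones; C3 dimethyl ketal) | CC(C)=CCC/C(C)=C/C=C/[C@](C)(CCC=C(C)C)[C@]1(CC=C(C)C)C(=O)C(OC)(OC)C(=O)[C@@](CC(=O)OCC[Si](C)(C)C)(CC=C(C)C)C1=O | intermediate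
20 | trione ester with C3 methylene | CC(C)=CCC/C(C)=C/C=C/[C@](C)(CCC=C(C)C)[C@]1(CC=C(C)C)C(=O)CC(=O)[C@@](CC(=O)OCC[Si](C)(C)C)(CC=C(C)C)C1=O | intermediate
21 | C2 methyl enol ether ester (C2–OMe, C4 ketone) | CC(C)=CCC/C(C)=C/C=C/[C@](C)(CCC=C(C)C)[C@]1(CC=C(C)C)C(OC)=CC(=O)[C@@](CC(=O)OCC[Si](C)(C)C)(CC=C(C)C)C1=O | intermediate
22 | C5-acetic acid with C2 methyl enol ether | CC(C)=CCC/C(C)=C/C=C/[C@](C)(CCC=C(C)C)[C@]1(CC=C(C)C)C(OC)=CC(=O)[C@@](CC(=O)O)(CC=C(C)C)C1=O | intermediate
23 | O-acyl thiohydroxamate (2-thioxopyridin-1-yl ester) of 22 | CC(C)=CCC/C(C)=C/C=C/[C@](C)(CCC=C(C)C)[C@]1(CC=C(C)C)C(OC)=CC(=O)[C@@](CC(=O)ON2C=CC=CC2=S)(CC=C(C)C)C1=O | intermediate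
24 | ring A methyl vinylogous ester with C5 iodomethyl and prenyl, C1 prenyl and the C8 dienyl side chain | CC(C)=CCC/C(C)=C/C=C/[C@](C)(CCC=C(C)C)[C@]1(CC=C(C)C)C(OC)=CC(=O)[C@@](CI)(CC=C(C)C)C1=O | intermediate
25 | bicyclic methyl vinylogous ester with complete ring B and C7 geranyl | CC(C)=CCC/C(C)=C/C[C@@H]1C[C@]2(CC=C(C)C)C(=O)[C@@](CC=C(C)C)(C(OC)=CC2=O)[C@@]1(C)CCC=C(C)C | intermediate
26 | 3-methoxybenzoyl chloride | COc1cccc(c1)C(Cl)=O | starting material
27 | C3 lithio derivative of 25 | CC(C)=CCC/C(C)=C/C[C@@H]1C[C@]2(CC=C(C)C)C(=O)[C@@](CC=C(C)C)(C(OC)=C([Li])C2=O)[C@@]1(C)CCC=C(C)C | intermediate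
28 | C3-(3-methoxybenzoyl) derivative of 25 | CC(C)=CCC/C(C)=C/C[C@@H]1C[C@]2(CC=C(C)C)C(=O)[C@@](CC=C(C)C)(C(OC)=C(C(=O)c3cccc(OC)c3)C2=O)[C@@]1(C)CCC=C(C)C | intermediate
29 | CNP0285073.1 | CC(C)=CCC/C(C)=C/C[C@@H]1C[C@]2(CC=C(C)C)C(=O)[C@@](CC=C(C)C)(C(=O)C(C(=O)c3cccc(O)c3)=C2O)[C@@]1(C)CCC=C(C)C | target

## Step count and least certain steps

Total step count: 17. Longest linear sequence: 15 steps (steps 3–17, from 5); steps 1 and 2 make iodide 4, which enters at step 7.

**Step 15 (key step).** The most likely failure is a 1,2-acyl migration of the β-keto C6 radical (3-exo attack on the C9 ketone or the C4 carbonyl, then ring expansion) that competes with ring closure. Beside it, premature reduction of the radical and loss of regio- or geometric control in the reduction of the allyl radical are possible. Fallback: setting out from 24, the C9 ketone is reduced first (NaBH4, MeOH/THF, 0 °C; the vinylogous ester carbonyl and the neopentyl iodide are inert) to the C9 carbinol F1. This removes the more reactive acyl acceptor next to the radical. F1 is cyclised under the tin hydride conditions to the bicyclic C9 carbinol F2, and oxidation with Dess–Martin periodinane comes back to the route at 25.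

**Step 11.** Single-electron reduction may go wrong by fragmentation of the weak C1–C8 bond from a C2 or C9 ketyl, which in 19 would release a diene-stabilised tertiary radical, or by pinacol-type coupling of the 1,3-diketone. Fallback: the ketal is carried through ring closure. Setting out from 19, fluoride cleavage of the ester gives the ketal acid F3. Its thiohydroxamate ester F4 is photolysed with iodoform as in step 14 to the ketal iodide F5, and radical cyclisation as in step 15 gives the bicyclic ketal F6. SmI2 then acts on the bicycle, in which C8 no longer carries the diene, to give the bicyclic trione F7, and methylation as in step 12 returns to the route at 25. The regioisomeric enol ether F8 that accompanies it is hydrolysed back to F7 with dilute acid. This order is not the first choice because the C4 ketone next to a ketal is a better acceptor for the C6 radical than the vinylogous ester carbonyl of 24.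

**Step 12.** Poor regioselectivity is the likely problem. The enolate oxygen on C4 is less shielded than the one on C2, which sits next to C1 and its tertiary C8 substituent. Methylation may therefore run mainly to the C4 methyl enol ether F9, which cannot be used in step 15. Fallback: the regiochemistry is decided in a hydrolysis instead of an alkylation.
- Setting out from 20, the mixture of 21 and F9 obtained under the step 12 conditions is O-methylated at the vinylogous ester carbonyl with Me3OBF4 (2,6-di-tert-butylpyridine, CH2Cl2, 0 °C).
- Both isomers give the same 2,4-dimethoxycyclohexenylium tetrafluoroborate F10.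
- Quenching with cold aqueous NaHCO3 lets water add to the less hindered terminus C4 of the cation. Loss of methanol from the hemiketal makes C4 the carbonyl and leaves the methyl group on O2, which comes back to the route at 21.
- The steric bias that works against 21 in the alkylation works for it here.
- Material that still emerges as F9 is hydrolysed to 20 (1 M HCl, THF) and used again.

**Step 5.** Etherification at the wrong oxygen (O2) or alkylation at C1 in the Mitsunobu reaction, or poor discrimination between chair and boat in the rearrangement, would each end in loss of the C1/C8 relationship. Fallback: setting out from 9, oxalyl chloride and catalytic DMF give the vinylogous chloride F11. Its regiochemistry can be established before the chloride is displaced by nerol 10 under NaH in THF (addition–elimination), which rejoins the route at 11 and then 12. If the rearrangement itself runs through a boat, geraniol takes the place of nerol, and the geranyl enol ether F12 is rearranged instead to deliver 12.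

**Step 7.** Insertion into the hindered vinyl group may be slow, so that homocoupling of 4 and base-induced cleavage of the non-enolisable diketone take over. Fallback: a base-free oxidative Heck reaction. Setting out from 4, Miyaura borylation (B2pin2, PdCl2(dppf), KOPh, toluene, 50 °C) gives the alkenylboronate F13. F13 is coupled with 13 under Pd(OAc)2 and benzoquinone without base. This enters the cycle through transmetalation to divalent palladium instead of oxidative addition, and comes back to the route at 14.

**Step 14.** The C6 radical may cyclise or rearrange before iodine transfer, and the diiodomethyl chain carrier may add to the diene. Fallback: the iodide is bypassed. Setting out from 22, thiohydroxamate ester 23 is prepared as in step 14 and photolysed with tert-butyl thiol in place of iodoform (Barton reductive decarboxylation). The C6 radical then closes ring B directly and the allyl radical is reduced by the thiol, coming back to the route at 25.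

## Further compounds

F1 | step 15 | C9 carbinol of 24 (C9–OH, either epimer; C5 iodomethyl retained) | CC(C)=CCC/C(C)=C/C=C/[C@](C)(CCC=C(C)C)[C@]1(CC=C(C)C)C(OC)=CC(=O)[C@@](CI)(CC=C(C)C)C1O
F2 | step 15 | bicyclic C9 carbinol corresponding to 25 | CC(C)=CCC/C(C)=C/C[C@@H]1C[C@]2(CC=C(C)C)C(O)[C@@](CC=C(C)C)(C(OC)=CC2=O)[C@@]1(C)CCC=C(C)C
F3 | step 11 | C5-acetic acid with C3 dimethyl ketal | CC(C)=CCC/C(C)=C/C=C/[C@](C)(CCC=C(C)C)[C@]1(CC=C(C)C)C(=O)C(OC)(OC)C(=O)[C@@](CC(=O)O)(CC=C(C)C)C1=O
F4 | step 11 | O-acyl thiohydroxamate (2-thioxopyridin-1-yl ester) of F3 | CC(C)=CCC/C(C)=C/C=C/[C@](C)(CCC=C(C)C)[C@]1(CC=C(C)C)C(=O)C(OC)(OC)C(=O)[C@@](CC(=O)ON2C=CC=CC2=S)(CC=C(C)C)C1=O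
F5 | step 11 | C5 iodomethyl compound with C3 dimethyl ketal | CC(C)=CCC/C(C)=C/C=C/[C@](C)(CCC=C(C)C)[C@]1(CC=C(C)C)C(=O)C(OC)(OC)C(=O)[C@@](CI)(CC=C(C)C)C1=O
F6 | step 11 | bicyclic 2,4,9-trione 3,3-dimethyl ketal | CC(C)=CCC/C(C)=C/C[C@@H]1C[C@]2(CC=C(C)C)C(=O)[C@@](CC=C(C)C)(C(=O)C(OC)(OC)C2=O)[C@@]1(C)CCC=C(C)C
F7 | step 11 | bicyclic 2,4,9-trione with C3 methylene | CC(C)=CCC/C(C)=C/C[C@@H]1C[C@]2(CC=C(C)C)C(=O)[C@@](CC=C(C)C)(C(=O)CC2=O)[C@@]1(C)CCC=C(C)C
F8 | step 11 | C4 methyl enol ether isomer of 25 | CC(C)=CCC/C(C)=C/C[C@@H]1C[C@]2(CC=C(C)C)C(=O)[C@@](CC=C(C)C)(C(=O)C=C2OC)[C@@]1(C)CCC=C(C)C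
F9 | step 12 | C4 methyl enol ether isomer of 21 (C4–OMe, C2 ketone) | CC(C)=CCC/C(C)=C/C=C/[C@](C)(CCC=C(C)C)[C@]1(CC=C(C)C)C(=O)C=C(OC)[C@@](CC(=O)OCC[Si](C)(C)C)(CC=C(C)C)C1=O
F10 | step 12 | 2,4-dimethoxycyclohexenylium tetrafluoroborate from 21 and F9 (dimethoxyallyl cation over C2–C3–C4, drawn with the charge on O4) | CC(C)=CCC/C(C)=C/C=C/[C@](C)(CCC=C(C)C)[C@]1(CC=C(C)C)C(OC)=CC(=[O+]C)[C@@](CC(=O)OCC[Si](C)(C)C)(CC=C(C)C)C1=O.F[B-](F)(F)F
F11 | step 5 | 3-chloro-5,6,6-trimethoxy-2-(3-methylbut-2-enyl)cyclohexa-2,4-dien-1-one (C9 vinylogous chloride) | COC1=CC(Cl)=C(CC=C(C)C)C(=O)C1(OC)OC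
F12 | step 5 | 3-[(2E)-3,7-dimethylocta-2,6-dienyloxy]-5,6,6-trimethoxy-2-(3-methylbut-2-enyl)cyclohexa-2,4-dien-1-one (O9 geranyl enol ether) | COC1=CC(OC/C=C(C)/CCC=C(C)C)=C(CC=C(C)C)C(=O)C1(OC)OC
F13 | step 7 | 2-[(E)-2,6-dimethylhepta-1,5-dienyl]-4,4,5,5-tetramethyl-1,3,2-dioxaborolane | CC(C)=CCC/C(C)=C/B1OC(C)(C)C(C)(C)O1
F0 | step 14 | none | none
A1 | alternative 1 | ring B ketone with C1 acetyl and C5 methyl ester, all four stereocentres set | CC(C)=CCC/C(C)=C/C[C@@H]1C[C@](C(=O)OC)(CC=C(C)C)C(=O)[C@@](CC=C(C)C)(C(C)=O)[C@@]1(C)CCC=C(C)C
A2 | alternative 2 | bicyclo[3.3.1]non-2-en-9-one with C4 tert-butyldimethylsilyl ether | CC(C)=CCC/C(C)=C/C[C@@H]1C[C@]2(CC=C(C)C)C(=O)[C@@](CC=C(C)C)(C=C[C@@H]2O[Si](C)(C)C(C)(C)C)[C@@]1(C)CCC=C(C)C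
A3 | alternative 3 | bicyclic C4 carbinol with C2 methyl enol ether | CC(C)=CCC/C(C)=C/C[C@@H]1C[C@]2(CC=C(C)C)C(=O)[C@@](CC=C(C)C)(C(OC)=C[C@H]2O)[C@@]1(C)CCC=C(C)C
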